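Links form when first end groups meet second end groups, while protic impurity takes first end groups from the same flask. Tuesday's and Sunday's stand closed at constant temperature, as charged here:

| flask | first end groups | second end groups | third end groups | protic impurity | temperature | remark | time |
|---|---|---|---|---|---|---|---|
| ochre | 0.029 M | 0.11 M | 0.055 M | 0.033 M | 20 °C | run made earlier |  |
| grey | 0.093 M | 0.11 M | 0.055 M | 0.033 M | 31 °C | run made earlier |  |
| teal | 0.11 M | 0.20 M | 0.055 M | 0.033 M | 20 °C | run made earlier |  |
| Tuesday's | 0.11 M | 0.110 M | 0.0550 M | 0.0330 M | 25 °C |  | 8.0 d |
| Sunday's | 0.040 M | 0.300 M | 0.0550 M | 0.0330 M | 25 °C |  | 8.0 d |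

| run | time / d | links / % | first end groups / % |
|---|---|---|---|
| ochre | 1.04 | 27.9 | 11.0 |
| ochre | 2.08 | 31.6 | 1.5 |
| ochre | 3.00 | 31.7 | 0.7 |
| ochre | 4.00 | 32.4 | 0 |
| grey | 0.333 | 31.0 | 31.4 |
| grey | 0.833 | 39.5 | 12.7 |
| grey | 1.67 | 42.5 | 3.6 |
| grey | 4.00 | 43.6 | 0.4 |
| teal | 1.04 | 46.0 | 16.6 |
| teal | 2.08 | 54.1 | 4.6 |
| teal | 3.00 | 54.8 | 1.3 |
| teal | 4.00 | 56.3 | 1.3 |

(scatter of a reading: 0.5 percentage points)

- which of the two ends with the higher amount of links, in percent of the first end groups charged ("neither" if they lie within 2 percentage points) (Tuesday's / Sunday's / neither)
- links at the end, in percent of the first end groups charged, Tuesday's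
- links at the end, in percent of the first end groups charged, Sunday's

- the numbers in the tables scatter with a standard deviation of 0.5 percentage points

Ochre's first end groups read 0% already at 4.00 d, earlier than the 8.0 d of both flasks, so their links should have stopped rising by then; that reading tells nothing of the other end groups.

Ochre, taking its non-link loss as impurity, leaves these fractions:

impurity 0.406, second end groups 0.915, S = 10.1

S is the selectivity factor: the logarithm of the impurity fraction left over that of the second end groups left. Link rate over quench rate is then second end groups / (S × impurity), which is 0.900 at Sunday's charge.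

Grey lost 56.4% of its charge without links, more than its impurity charge of 35.5%, so a further route exists. S is therefore reserved for Sunday's, and Tuesday's is left to the forecast. My trial for Sunday's, a link share of 0.5:

S law: impurity left 0.498; balance: 0.394

The law leaves more, so the share lies above 0.5.

The forecast says Sunday's, with 46.8% for Tuesday's and 55.5% for Sunday's, holding that “temperature hardly affects selectivity”. At its Sunday's share, the law gives 0.460 and the balance 0.461.

The flasks give Sunday's: Tuesday's 41.9%, Sunday's 56.8%. The forecast held.

    first end groups + second end groups → links (k = 0.510 /M/h, Ea = 74.0 kJ/mol)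
    second end groups + third end groups → links of the second sort (k = 0.150 /M/h, Ea = 83.0 kJ/mol)
    2 third end groups → homo dimer (k = 0.0210 /M/h, Ea = 90.0 kJ/mol)
    first end groups + protic impurity → quenched substrate (k = 4.20 /M/h, Ea = 57.0 kJ/mol)
    first end groups + links → side product (k = 0.240 /M/h, Ea = 80.0 kJ/mol)
    (constants at 25 °C)

In Sunday's at 0.705 d, the link step uses first end groups 1.8 times as fast as quenching; the 0.900 was reckoned for the charge, another moment, so the two are not held against each other. With S, Sunday's link share leaves 45.1% of the impurity, against 50% found at 8.00 d, when side product stands at 2.30%.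

In a flask like Sunday's but with 0.18 M of second end groups, link rate over quench rate starts at 0.540. At a share of 0.5, the law gives 0.304 and the balance 0.394, so its share lies below 0.5. The flask gives 46.2%.

The readings were generated by integration with made-up constants; scatter was added.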